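**Retrosynthetic overview**

- The target is a trans-2,3-diaryl-2,3-dihydrobenzofuran. Its dihydrofuran ring (O1–C2–C3–C3a–C7a) is cut at C2–C3 and C2–O1 in one [4+1] step: O1, C7a, C3a and C3 come from an o-quinone methide of the lower stilbene unit, and C2 comes from a chiral benzylic sulfonium ylide carrying the 2,4-dioxygenated ring.
- Enabling feature: C3a lies between two phenolic oxygens (O1 on C7a and the OH on C4), so C3 is the benzylic carbon of a 2-substituted resorcinol. An ortho phenol is therefore available to form the o-quinone methide (C7a=O, C3a=C3), and the carbon between the two oxygens can be bought as an aldehyde. C2 is a benzylic CH with an o,p-dioxygenated aryl group, i.e. a benzyl carbenoid.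
- The o-quinone methide precursor is a 2-(1-tosylbenzyl)phenol, made by aryl Grignard addition to a 2-hydroxy-6-silyloxy-4-styrylbenzaldehyde and sulfinic acid exchange. The stilbene comes from a Mizoroki–Heck reaction.
- Ring order: the four benzene rings are bought. The dihydrofuran ring is the only ring made and is closed last, with both stereocentres set in that step. One global desilylation ends the route.

Key step: step 11

Assumption (chemistry): the benzylic ylide of (1R,4R,5R)-isothiocineole is taken, by analogy with its additions to aldehydes and imines, to deliver the 2S centre; if the antipodal series should result, the enantiomeric sulfide is used instead with no other change.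

Abbreviation: TIPSO = triisopropylsilyloxy.

**Route**

Step 1
Reactants: 1 4-bromo-2,6-dimethoxybenzaldehyde
Product: 2 4-bromo-2,6-dihydroxybenzaldehyde
Conditions: BBr3 (3 equiv), CH2Cl2, −78 → 0 °C; H2O
Reagents that add atoms: none
Why: Lewis-acid cleavage of both aryl methyl ethers (BBr3 demethylation), assisted by chelation to the ortho aldehyde; no stereocentre is involved.

Step 2
Reactants: 2 4-bromo-2,6-dihydroxybenzaldehyde
Product: 3 4-bromo-2-hydroxy-6-(triisopropylsilyloxy)benzaldehyde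
Conditions: TIPSCl (1.05 equiv), imidazole (2.2 equiv), CH2Cl2, 0 °C
Reagents that add atoms: triisopropylsilyl chloride, CC(C)[Si](Cl)(C(C)C)C(C)C
Why: Phenol silylation that should stop at the mono-ether, because the remaining OH is locked in the hydrogen bond to the aldehyde and a second bulky TIPS group goes on far more slowly.

Step 3
Reactants: 4 2-methoxy-4-vinylphenol
Product: 5 triisopropyl(2-methoxy-4-vinylphenoxy)silane
Conditions: TIPSCl (1.2 equiv), imidazole (2.5 equiv), DMF, rt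
Reagents that add atoms: triisopropylsilyl chloride, CC(C)[Si](Cl)(C(C)C)C(C)C
Why: Standard imidazole-mediated silylation of a phenol; the styrene is untouched.

Step 4
Reactants: 3 4-bromo-2-hydroxy-6-(triisopropylsilyloxy)benzaldehyde; 5 triisopropyl(2-methoxy-4-vinylphenoxy)silane
Product: 6 2-hydroxy-4-[(E)-2-(3-methoxy-4-TIPSO-phenyl)ethenyl]-6-TIPSO-benzaldehyde
Conditions: Pd(OAc)2 (5 mol %), P(o-tol)3 (10 mol %), Et3N (3 equiv), DMF, 90 °C
Reagents that add atoms: none
Why: Mizoroki–Heck reaction of an electron-poor, unhindered aryl bromide with a styrene; syn-insertion and syn-β-hydride elimination give the (E)-stilbene, and the free phenol and aryl TIPS ethers are tolerated.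

Step 5
Reactants: 7 5-bromobenzene-1,3-diol
Product: 8 1-bromo-3,5-bis(triisopropylsilyloxy)benzene
Conditions: TIPSCl (2.4 equiv), imidazole (5 equiv), DMF, rt
Reagents that add atoms: triisopropylsilyl chloride, CC(C)[Si](Cl)(C(C)C)C(C)C
Why: Standard double phenol silylation.

Step 6
Reactants: 6 2-hydroxy-4-[(E)-2-(3-methoxy-4-TIPSO-phenyl)ethenyl]-6-TIPSO-benzaldehyde; 8 1-bromo-3,5-bis(triisopropylsilyloxy)benzene
Product: 10 rac-[3,5-bis(TIPSO)phenyl]{2-hydroxy-4-[(E)-2-(3-methoxy-4-TIPSO-phenyl)ethenyl]-6-TIPSO-phenyl}methanol, via Grignard reagent 9 (not isolated)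
Conditions: 8, Mg turnings, THF, 40 °C; then 6 (0.45 equiv relative to 9), THF, −78 → −20 °C; cold sat. aq. NH4Cl
Reagents that add atoms: none
Why: Grignard formation and 1,2-addition to a salicylaldehyde (the first equivalent deprotonates the phenol); the carbinol centre forms racemic, which does not matter because it becomes sp2 in step 11, and the cold quench should prevent O→O silyl migration.

Step 7
Reactants: 10 rac-[3,5-bis(TIPSO)phenyl]{2-hydroxy-4-[(E)-2-(3-methoxy-4-TIPSO-phenyl)ethenyl]-6-TIPSO-phenyl}methanol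
Product: 11 rac-2-{[3,5-bis(TIPSO)phenyl](4-methylphenylsulfonyl)methyl}-5-[(E)-2-(3-methoxy-4-TIPSO-phenyl)ethenyl]-3-TIPSO-phenol
Conditions: p-TolSO2H (1.5 equiv), CH2Cl2, 4 Å MS, rt
Reagents that add atoms: p-toluenesulfinic acid, Cc1ccc(cc1)S(=O)O
Why: Acid-promoted ionisation of the o-hydroxybenzhydrol and S-attack of the sulfinate give the bench-stable 2-(1-tosylalkyl)phenol, the established type of o-quinone methide precursor for basic conditions.

Step 8
Reactants: 12 2,4-dihydroxybenzaldehyde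
Product: 13 2,4-bis(triisopropylsilyloxy)benzaldehyde
Conditions: TIPSCl (2.5 equiv), imidazole (5 equiv), DMAP (cat.), DMF, 40 °C
Reagents that add atoms: triisopropylsilyl chloride, CC(C)[Si](Cl)(C(C)C)C(C)C
Why: Standard phenol silylation; excess reagent and mild heating also cover the hydrogen-bonded 2-OH.

Step 9
Reactants: 13 2,4-bis(triisopropylsilyloxy)benzaldehyde
Product: 14 [2,4-bis(triisopropylsilyloxy)phenyl]methanol
Conditions: NaBH4, THF/MeOH, 0 °C
Reagents that add atoms: none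
Why: Borohydride reduction of an aryl aldehyde; low temperature and the bulk of TIPS should prevent migration of the ortho silyl group.

Step 10
Reactants: 14 [2,4-bis(triisopropylsilyloxy)phenyl]methanol; 15 (1R,4R,5R)-isothiocineole
Product: 16 S-[2,4-bis(TIPSO)benzyl]-(1R,4R,5R)-isothiocineolium triflate (benzyl on the exo lone pair of sulfur)
Conditions: TfOH (1.0 equiv), CH2Cl2, −40 → 0 °C; precipitation with Et2O/pentane
Reagents that add atoms: trifluoromethanesulfonic acid, OS(=O)(=O)C(F)(F)F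
Why: Acid-mediated S-alkylation of a sulfide by an electron-rich benzylic alcohol (SN1 through the 2,4-bis(silyloxy)benzyl cation), a known way to benzylic sulfonium salts; attack through the less hindered exo lone pair should give one diastereomer at sulfur.

Step 11
Reactants: 11 rac-2-{[3,5-bis(TIPSO)phenyl](4-methylphenylsulfonyl)methyl}-5-[(E)-2-(3-methoxy-4-TIPSO-phenyl)ethenyl]-3-TIPSO-phenol; 16 S-[2,4-bis(TIPSO)benzyl]-(1R,4R,5R)-isothiocineolium triflate (1.5 equiv)
Product: 20 (2S,3S)-hexakis(TIPS) ether of the target, via o-quinone methide 17 (not isolated), via sulfonium ylide 18 (not isolated), via betaine 19 (not isolated)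
Conditions: Cs2CO3 (3 equiv), MeCN/CH2Cl2 (1:1), 4 Å MS, −20 → 0 °C; chromatography
Reagents that add atoms: none
Why: Proposed new method: Cs2CO3 turns 11 into its phenoxide, which expels p-toluenesulfinate to give o-quinone methide 17 (C7a=O, exocyclic C3a=C3), and deprotonates 16 to ylide 18; the ylide carbon (future C2) adds to C3 of 17 with rearomatisation to give betaine 19, whose phenoxide oxygen then displaces the sulfide at C2. The closest known reaction types are the base-mediated [4+1] annulation of 2-(1-tosylalkyl)phenol-derived o-quinone methides with carbonyl-stabilised sulfur ylides, which gives trans-2,3-dihydrobenzofurans, and the asymmetric epoxidation and aziridination with benzylic ylides of isothiocineole; new here is the union of the two, a chiral semistabilised benzylic ylide on an o-quinone methide. The dihydrofuran ring is closed by a 5-exo-tet SN2 O-alkylation (O1–C2 bond, sulfide leaving exocyclically) after the intermolecular C2–C3 bond formation. C2 is controlled by the reagent, since the bicyclic sulfide exposes one face of the ylide carbon and the SN2 closure inverts this centre to 2S; C3 is set relative to C2 in the addition step, where the transition state that keeps the two aryl groups apart leads after closure to the trans (2S,3S) ring. The step needs C–C attack on 17 to outrun O-benzylation of the phenoxide by 16 and quenching of 18 by acidic protons, which the fast sulfinate loss to the aryl-conjugated methide, the single free OH of 11 and the silyl ether on the second ortho oxygen should secure, and it needs trans over cis selectivity, which the steric demand of the two vicinal aryl groups should secure. Any cis isomer is removed by chromatography and is not epimerised at C2, because that would feed the antipodal series.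

Step 12
Reactants: 20 (2S,3S)-hexakis(TIPS) ether of the target
Product: 21 4-[(2S,3S)-3-(3,5-dihydroxyphenyl)-4-hydroxy-6-[(E)-2-(4-hydroxy-3-methoxyphenyl)ethenyl]-2,3-dihydro-1-benzofuran-2-yl]benzene-1,3-diol (target)
Conditions: TBAF (8 equiv), AcOH (8 equiv), THF, 0 °C, degassed; reversed-phase chromatography
Reagents that add atoms: none
Why: Fluoride cleavage of the six aryl silyl ethers; the acetic acid buffer keeps the polyphenol protonated, so that neither the stilbene, the methyl ether nor the trans-dihydrobenzofuran centres should be touched.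

**Compound list**

1 | 4-bromo-2,6-dimethoxybenzaldehyde | COc1cc(Br)cc(OC)c1C=O | starting material
2 | 4-bromo-2,6-dihydroxybenzaldehyde | O=Cc1c(O)cc(Br)cc1O | intermediate
3 | 4-bromo-2-hydroxy-6-(triisopropylsilyloxy)benzaldehyde | O=Cc1c(O)cc(Br)cc1O[Si](C(C)C)(C(C)C)C(C)C | intermediate
4 | 2-methoxy-4-vinylphenol | COc1cc(C=C)ccc1O | starting material
5 | triisopropyl(2-methoxy-4-vinylphenoxy)silane | COc1cc(C=C)ccc1O[Si](C(C)C)(C(C)C)C(C)C | intermediate
6 | 2-hydroxy-4-[(E)-2-(3-methoxy-4-TIPSO-phenyl)ethenyl]-6-TIPSO-benzaldehyde | COc1cc(/C=C/c2cc(O)c(C=O)c(O[Si](C(C)C)(C(C)C)C(C)C)c2)ccc1O[Si](C(C)C)(C(C)C)C(C)C | intermediate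
7 | 5-bromobenzene-1,3-diol | Oc1cc(O)cc(Br)c1 | starting material
8 | 1-bromo-3,5-bis(triisopropylsilyloxy)benzene | CC(C)[Si](Oc1cc(Br)cc(O[Si](C(C)C)(C(C)C)C(C)C)c1)(C(C)C)C(C)C | intermediate
9 | 3,5-bis(triisopropylsilyloxy)phenylmagnesium bromide | CC(C)[Si](Oc1cc([Mg]Br)cc(O[Si](C(C)C)(C(C)C)C(C)C)c1)(C(C)C)C(C)C | intermediate (not isolated)
10 | rac-[3,5-bis(TIPSO)phenyl]{2-hydroxy-4-[(E)-2-(3-methoxy-4-TIPSO-phenyl)ethenyl]-6-TIPSO-phenyl}methanol | COc1cc(/C=C/c2cc(O)c(C(O)c3cc(O[Si](C(C)C)(C(C)C)C(C)C)cc(O[Si](C(C)C)(C(C)C)C(C)C)c3)c(O[Si](C(C)C)(C(C)C)C(C)C)c2)ccc1O[Si](C(C)C)(C(C)C)C(C)C | intermediate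
11 | rac-2-{[3,5-bis(TIPSO)phenyl](4-methylphenylsulfonyl)methyl}-5-[(E)-2-(3-methoxy-4-TIPSO-phenyl)ethenyl]-3-TIPSO-phenol | COc1cc(/C=C/c2cc(O)c(C(c3cc(O[Si](C(C)C)(C(C)C)C(C)C)cc(O[Si](C(C)C)(C(C)C)C(C)C)c3)S(=O)(=O)c3ccc(C)cc3)c(O[Si](C(C)C)(C(C)C)C(C)C)c2)ccc1O[Si](C(C)C)(C(C)C)C(C)C | intermediate
12 | 2,4-dihydroxybenzaldehyde | O=Cc1ccc(O)cc1O | starting material
13 | 2,4-bis(triisopropylsilyloxy)benzaldehyde | O=Cc1ccc(O[Si](C(C)C)(C(C)C)C(C)C)cc1O[Si](C(C)C)(C(C)C)C(C)C | intermediate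
14 | [2,4-bis(triisopropylsilyloxy)phenyl]methanol | OCc1ccc(O[Si](C(C)C)(C(C)C)C(C)C)cc1O[Si](C(C)C)(C(C)C)C(C)C | intermediate
15 | (1R,4R,5R)-isothiocineole, (1R,4R,5R)-4,7,7-trimethyl-6-thiabicyclo[3.2.1]octane | C[C@@H]1CC[C@@H]2C[C@H]1SC2(C)C | starting material
16 | S-[2,4-bis(TIPSO)benzyl]-(1R,4R,5R)-isothiocineolium triflate, benzyl exo on sulfur | C[C@@H]1CC[C@@H]2C[C@H]1[S@@+](Cc1ccc(O[Si](C(C)C)(C(C)C)C(C)C)cc1O[Si](C(C)C)(C(C)C)C(C)C)C2(C)C.[O-]S(=O)(=O)C(F)(F)F | intermediate
17 | o-quinone methide: 6-[3,5-bis(TIPSO)benzylidene]-3-[(E)-2-(3-methoxy-4-TIPSO-phenyl)ethenyl]-5-TIPSO-cyclohexa-2,4-dien-1-one (exocyclic C=C geometry not fixed) | COc1cc(/C=C/C2=CC(=O)C(=Cc3cc(O[Si](C(C)C)(C(C)C)C(C)C)cc(O[Si](C(C)C)(C(C)C)C(C)C)c3)C(O[Si](C(C)C)(C(C)C)C(C)C)=C2)ccc1O[Si](C(C)C)(C(C)C)C(C)C | intermediate (not isolated)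
18 | sulfonium ylide: [2,4-bis(TIPSO)phenyl]methylide of 16 | C[C@@H]1CC[C@@H]2C[C@H]1[S@@+]([CH-]c1ccc(O[Si](C(C)C)(C(C)C)C(C)C)cc1O[Si](C(C)C)(C(C)C)C(C)C)C2(C)C | intermediate (not isolated)
19 | betaine: phenoxide with the sulfonium group on the future C2 and the C3 centre already set | COc1cc(/C=C/c2cc(O[Si](C(C)C)(C(C)C)C(C)C)c(c([O-])c2)[C@H](c2cc(O[Si](C(C)C)(C(C)C)C(C)C)cc(O[Si](C(C)C)(C(C)C)C(C)C)c2)[C@H](c2ccc(O[Si](C(C)C)(C(C)C)C(C)C)cc2O[Si](C(C)C)(C(C)C)C(C)C)[S@@+]2[C@@H]3C[C@@H](CC[C@H]3C)C2(C)C)ccc1O[Si](C(C)C)(C(C)C)C(C)C | intermediate (not isolated)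
20 | (2S,3S)-2-[2,4-bis(TIPSO)phenyl]-3-[3,5-bis(TIPSO)phenyl]-6-[(E)-2-(3-methoxy-4-TIPSO-phenyl)ethenyl]-4-TIPSO-2,3-dihydro-1-benzofuran | COc1cc(/C=C/c2cc(O[Si](C(C)C)(C(C)C)C(C)C)c3c(c2)O[C@H](c2ccc(O[Si](C(C)C)(C(C)C)C(C)C)cc2O[Si](C(C)C)(C(C)C)C(C)C)[C@H]3c2cc(O[Si](C(C)C)(C(C)C)C(C)C)cc(O[Si](C(C)C)(C(C)C)C(C)C)c2)ccc1O[Si](C(C)C)(C(C)C)C(C)C | intermediate
21 | 4-[(2S,3S)-3-(3,5-dihydroxyphenyl)-4-hydroxy-6-[(E)-2-(4-hydroxy-3-methoxyphenyl)ethenyl]-2,3-dihydro-1-benzofuran-2-yl]benzene-1,3-diol | COc1cc(/C=C/c2cc(O)c3c(c2)O[C@H](c2ccc(O)cc2O)[C@H]3c2cc(O)cc(O)c2)ccc1O | target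

**Step count and risks**

Total step count: 12. Longest linear sequence: 7 steps (steps 1, 2, 4, 6, 7, 11, 12).

Steps most likely to fail:

1. Step 11 (proposed new method). The ylide addition may show poor trans/cis or facial selectivity. The phenoxide may be O-benzylated by the sulfonium salt, or the ylide may decay (for example by 1,4-silyl migration) before it meets the o-quinone methide. The fallback uses known chemistry, sets out from 10 and comes back at 20.
   - Oxidation of 10 with MnO2 (CH2Cl2, rt) gives the o-hydroxybenzophenone F1.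
   - Mitsunobu etherification of its phenol with alcohol 14 (PPh3, DIAD, THF) gives the benzyl ether ketone F2.
   - Condensation with hydrazine (N2H4·H2O, cat. AcOH, EtOH, heat) gives the hydrazone F3.
   - MnO2 oxidation gives the diaryldiazomethane F4, which is not isolated.
   - Treatment with Rh2(S-PTAD)4 (or its enantiomer, whichever delivers 3S) brings about the donor/donor carbene 1,5 C–H insertion into the benzylic O–CH2 group, which should give the cis-(2R,3S)-dihydrobenzofuran F5.
   - A catalytic Brønsted acid (TFA, CH2Cl2, low temperature) then ionises the C2–O bond of the o,p-dioxygenated benzylic ether and recloses it to the more stable trans isomer 20, with C3 untouched.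

2. Step 10. Acid-promoted ionisation of the very electron-rich benzylic alcohol may be followed by loss of a silyl group and oligomerisation through a quinone methide instead of capture by the sulfide. The fallback sets out from 14 and comes back at 16. An Appel reaction (CBr4, PPh3, CH2Cl2, 0 °C) gives the benzylic bromide F6. This is used crude for SN2 alkylation of 15 under neutral two-phase conditions with anion exchange (LiOTf, CH2Cl2/H2O, rt), so that no strong acid is present.

3. Step 6. The C4–O silyl group may migrate to the benzylic magnesium alkoxide, or addition to the deactivated phenoxide-aldehyde may stay incomplete. The fallback sets out from 8 and comes back at 10. Bromine–lithium exchange and borylation (n-BuLi, THF, −78 °C; B(OiPr)3; aq. NH4Cl) give the arylboronic acid F7. F7 is added to aldehyde 6 by rhodium(I)-catalysed 1,2-addition ([Rh(cod)OH]2 cat., dioxane/H2O, 50 °C), where the carbinol is protonated as it forms and no hard alkoxide arises.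

**Further compounds**

F1 | step 11 | [3,5-bis(TIPSO)phenyl]{2-hydroxy-4-[(E)-2-(3-methoxy-4-TIPSO-phenyl)ethenyl]-6-TIPSO-phenyl}methanone | COc1cc(/C=C/c2cc(O)c(C(=O)c3cc(O[Si](C(C)C)(C(C)C)C(C)C)cc(O[Si](C(C)C)(C(C)C)C(C)C)c3)c(O[Si](C(C)C)(C(C)C)C(C)C)c2)ccc1O[Si](C(C)C)(C(C)C)C(C)C
F2 | step 11 | {2-[2,4-bis(TIPSO)benzyloxy]-4-[(E)-2-(3-methoxy-4-TIPSO-phenyl)ethenyl]-6-TIPSO-phenyl}[3,5-bis(TIPSO)phenyl]methanone | COc1cc(/C=C/c2cc(OCc3ccc(O[Si](C(C)C)(C(C)C)C(C)C)cc3O[Si](C(C)C)(C(C)C)C(C)C)c(C(=O)c3cc(O[Si](C(C)C)(C(C)C)C(C)C)cc(O[Si](C(C)C)(C(C)C)C(C)C)c3)c(O[Si](C(C)C)(C(C)C)C(C)C)c2)ccc1O[Si](C(C)C)(C(C)C)C(C)C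
F3 | step 11 | hydrazone of ketone F2 | COc1cc(/C=C/c2cc(OCc3ccc(O[Si](C(C)C)(C(C)C)C(C)C)cc3O[Si](C(C)C)(C(C)C)C(C)C)c(C(=NN)c3cc(O[Si](C(C)C)(C(C)C)C(C)C)cc(O[Si](C(C)C)(C(C)C)C(C)C)c3)c(O[Si](C(C)C)(C(C)C)C(C)C)c2)ccc1O[Si](C(C)C)(C(C)C)C(C)C
F4 | step 11 | diaryldiazomethane from F3 (not isolated) | COc1cc(/C=C/c2cc(OCc3ccc(O[Si](C(C)C)(C(C)C)C(C)C)cc3O[Si](C(C)C)(C(C)C)C(C)C)c(C(=[N+]=[N-])c3cc(O[Si](C(C)C)(C(C)C)C(C)C)cc(O[Si](C(C)C)(C(C)C)C(C)C)c3)c(O[Si](C(C)C)(C(C)C)C(C)C)c2)ccc1O[Si](C(C)C)(C(C)C)C(C)C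
F5 | step 11 | (2R,3S)-cis isomer of 20 | COc1cc(/C=C/c2cc(O[Si](C(C)C)(C(C)C)C(C)C)c3c(c2)O[C@@H](c2ccc(O[Si](C(C)C)(C(C)C)C(C)C)cc2O[Si](C(C)C)(C(C)C)C(C)C)[C@H]3c2cc(O[Si](C(C)C)(C(C)C)C(C)C)cc(O[Si](C(C)C)(C(C)C)C(C)C)c2)ccc1O[Si](C(C)C)(C(C)C)C(C)C
F6 | step 10 | 2,4-bis(triisopropylsilyloxy)benzyl bromide | BrCc1ccc(O[Si](C(C)C)(C(C)C)C(C)C)cc1O[Si](C(C)C)(C(C)C)C(C)C
F7 | step 6 | [3,5-bis(triisopropylsilyloxy)phenyl]boronic acid | OB(O)c1cc(O[Si](C(C)C)(C(C)C)C(C)C)cc(O[Si](C(C)C)(C(C)C)C(C)C)c1
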